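**Retrosynthetic overview** (atom labels C1–C15 follow germacrane numbering of the target)
1. Target 26 ⇐ acetylation and hydroxyl-directed epoxidation of macrocyclic allylic alcohol 24 (oxirane formed last).
2. Ten-membered carbocycle, then the α-methylene lactone ⇐ one operation on acyclic enal–allylboronate 21: chiral phosphoric acid-catalysed intramolecular allylboration (C6–C7) followed by lactonisation.
3. 21 ⇐ Negishi coupling on bromoacrylate 17 ⇐ SN2 of epoxy acid 3 on chloride 16 ⇐ organocatalytic α-chlorination/olefination of aldehyde 12 (sets C8).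
4. 12 ⇐ Claisen rearrangement (C8–C9 bond, trans C1=C10) of allylic alcohol 10 ⇐ nerol-derived aldehyde 6 + 2-lithioallyl silyl ether 9.
5. Acid 3 ⇐ organocatalytic asymmetric epoxidation of tiglic aldehyde 1.

Assumption: the sense of induction of the three chiral organocatalysts (steps 1, 9, 13) is taken from the closest simple cases and has not been verified for these substrates; if a sense is opposite, the mirror-image (or pseudo-enantiomeric) catalyst is used.

TRIP = 3,3'-bis(2,4,6-triisopropylphenyl)-1,1'-binaphthyl-2,2'-diyl hydrogen phosphate; TBS = tert-butyldimethylsilyl; TES = triethylsilyl; Bpin = 4,4,5,5-tetramethyl-1,3,2-dioxaborolan-2-yl.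

**Step 1**
Reactants: 1 (E)-2-methylbut-2-enal (tiglic aldehyde)
Product: 2 (2R,3S)-2,3-dimethyloxirane-2-carbaldehyde
Conditions: 9-amino-9-deoxy-epi-quinine (10 mol%), (R)-TRIP (20 mol%), 50% aq. H2O2, THF, 50 °C
Reagents that add atoms: hydrogen peroxide, OO
Why: Iminium-activated nucleophilic epoxidation of an α-branched enal, in which the chiral primary amine/chiral phosphate ion pair selects the face for peroxide addition and ring closure, so both oxirane centres are set by asymmetric organocatalysis and the E geometry is carried over as cis methyls.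

**Step 2**
Reactants: 2 (2R,3S)-2,3-dimethyloxirane-2-carbaldehyde
Product: 3 (2R,3S)-2,3-dimethyloxirane-2-carboxylic acid
Conditions: NaClO2, NaH2PO4, 2-methylbut-2-ene, t-BuOH/H2O, 0 °C
Reagents that add atoms: sodium chlorite, [Na+].[O-]Cl=O
Why: Pinnick oxidation converts the aldehyde to the acid without touching the oxirane or the non-epimerisable quaternary centre.

**Step 3**
Reactants: 4 nerol
Product: 5 triethyl{[(2Z)-3,7-dimethylocta-2,6-dien-1-yl]oxy}silane
Conditions: Et3SiCl, imidazole, CH2Cl2, 0 °C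
Reagents that add atoms: chlorotriethylsilane, CC[Si](Cl)(CC)CC
Why: Standard silylation masks the future C6 oxygen as a TES ether that can later be oxidised directly.

**Step 4**
Reactants: 5 triethyl{[(2Z)-3,7-dimethylocta-2,6-dien-1-yl]oxy}silane
Product: 6 (4Z)-4-methyl-6-(triethylsilyloxy)hex-4-enal
Conditions: O3 (1.0 equiv), pyridine (cat.), CH2Cl2, −78 °C; then Me2S
Reagents that add atoms: ozone, [O-][O+]=O
Why: Chemoselective ozonolysis cleaves the electron-rich isopropylidene alkene in preference to the alkene deactivated by the allylic silyloxy group, leaving the Z alkene (future C4=C5) intact.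

**Step 5**
Reactants: 7 2-bromoprop-2-en-1-ol
Product: 8 (2-bromoprop-2-en-1-yloxy)(tert-butyl)dimethylsilane
Conditions: TBSCl, imidazole, DMF, rt
Reagents that add atoms: tert-butyldimethylsilyl chloride, CC(C)(C)[Si](C)(C)Cl
Why: Standard silylation protects the future C14 oxygen so that the vinyl bromide can be lithiated.

**Step 6**
Reactants: 8 (2-bromoprop-2-en-1-yloxy)(tert-butyl)dimethylsilane; 6 (4Z)-4-methyl-6-(triethylsilyloxy)hex-4-enal
Product: 10 rac-(6Z)-2-[(tert-butyldimethylsilyloxy)methyl]-6-methyl-8-(triethylsilyloxy)octa-1,6-dien-3-ol, via vinyllithium 9 (not isolated)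
Conditions: t-BuLi (2.1 equiv), Et2O, −78 °C; then 6, −78 °C; H2O
Reagents that add atoms: none
Why: Bromine–lithium exchange and 1,2-addition to the aldehyde join C1 to C10; the carbinol centre is left racemic because step 7 erases it.

**Step 7**
Reactants: 10 rac-(6Z)-2-[(tert-butyldimethylsilyloxy)methyl]-6-methyl-8-(triethylsilyloxy)octa-1,6-dien-3-ol
Product: 12 (4Z,8Z)-4-[(tert-butyldimethylsilyloxy)methyl]-8-methyl-10-(triethylsilyloxy)deca-4,8-dienal, via allyl vinyl ether 11 (not isolated)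
Conditions: EtOCH=CH2, Hg(OAc)2 (0.2 equiv), reflux; then xylenes, 140 °C
Reagents that add atoms: ethyl vinyl ether, C=COCC
Why: Transvinylation followed by Claisen rearrangement through a chair with the C2 chain equatorial forges C8–C9 and the trisubstituted C1=C10 alkene with C2 trans to C9 (cis to C14), as needed for the trans ring alkene.

**Step 8**
Reactants: 13 methyl 2-[bis(2,2,2-trifluoroethoxy)phosphoryl]acetate
Product: 14 methyl 2-bromo-2-[bis(2,2,2-trifluoroethoxy)phosphoryl]acetate (racemic)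
Conditions: NaH, THF, 0 °C; then Br2, −78 °C
Reagents that add atoms: bromine, BrBr
Why: Enolate bromination gives the bromo analogue of the Still–Gennari phosphonate used in step 9.

**Step 9**
Reactants: 12 (4Z,8Z)-4-[(tert-butyldimethylsilyloxy)methyl]-8-methyl-10-(triethylsilyloxy)deca-4,8-dienal; 14 methyl 2-bromo-2-[bis(2,2,2-trifluoroethoxy)phosphoryl]acetate
Product: 16 methyl (2E,4S,6Z,10Z)-2-bromo-4-chloro-6-[(tert-butyldimethylsilyloxy)methyl]-10-methyl-12-(triethylsilyloxy)dodeca-2,6,10-trienoate, via chloroaldehyde 15 (not isolated)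
Conditions: N-chlorosuccinimide, (2R,5R)-2,5-diphenylpyrrolidine (10 mol%), CH2Cl2, 0 °C; pentane, filter; then 14, KOt-Bu, 18-crown-6, THF, −78 °C
Reagents that add atoms: N-chlorosuccinimide, O=C1CCC(=O)N1Cl
Why: Enamine-mediated α-chlorination, in which the C2-symmetric pyrrolidine shields one enamine face, sets C8 as the (S)-chloride (first stereocentre of this fragment, by asymmetric organocatalysis), and the Still–Gennari-type Horner–Wadsworth–Emmons olefination then places the ester cis to C8 (E-bromoacrylate).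

**Step 10**
Reactants: 16 methyl (2E,4S,6Z,10Z)-2-bromo-4-chloro-6-[(tert-butyldimethylsilyloxy)methyl]-10-methyl-12-(triethylsilyloxy)dodeca-2,6,10-trienoate; 3 (2R,3S)-2,3-dimethyloxirane-2-carboxylic acid
Product: 17 methyl (2E,4R,6Z,10Z)-2-bromo-4-{[(2R,3S)-2,3-dimethyloxirane-2-carbonyl]oxy}-6-[(tert-butyldimethylsilyloxy)methyl]-10-methyl-12-(triethylsilyloxy)dodeca-2,6,10-trienoate
Conditions: 3, Cs2CO3 (0.55 equiv), DMF, 0 °C → rt
Reagents that add atoms: none
Why: SN2 displacement of the ester-activated allylic chloride by the caesium carboxylate inverts C8 to the (8R)-ester and never exposes a free hydroxyl cis to the ester, which would close to a butenolide.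

**Step 11**
Reactants: 17 methyl (2E,4R,6Z,10Z)-2-bromo-4-{[(2R,3S)-2,3-dimethyloxirane-2-carbonyl]oxy}-6-[(tert-butyldimethylsilyloxy)methyl]-10-methyl-12-(triethylsilyloxy)dodeca-2,6,10-trienoate; 18 2-(iodomethyl)-4,4,5,5-tetramethyl-1,3,2-dioxaborolane
Product: 20 methyl (2Z,4R,6Z,10Z)-4-{[(2R,3S)-2,3-dimethyloxirane-2-carbonyl]oxy}-6-[(tert-butyldimethylsilyloxy)methyl]-10-methyl-2-[(4,4,5,5-tetramethyl-1,3,2-dioxaborolan-2-yl)methyl]-12-(triethylsilyloxy)dodeca-2,6,10-trienoate, via borylmethylzinc iodide 19 (not isolated)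
Conditions: 18, Zn dust, THF, rt; then 17, Pd(PPh3)4 (5 mol%), THF, rt
Reagents that add atoms: none
Why: Zinc insertion and Negishi coupling at the reactive α-bromoacrylate proceed with retention of alkene geometry, giving the 2-alkoxycarbonyl allylboronate with CH2B trans to C8 (E-crotyl type).

**Step 12**
Reactants: 20 methyl (2Z,4R,6Z,10Z)-4-{[(2R,3S)-2,3-dimethyloxirane-2-carbonyl]oxy}-6-[(tert-butyldimethylsilyloxy)methyl]-10-methyl-2-[(4,4,5,5-tetramethyl-1,3,2-dioxaborolan-2-yl)methyl]-12-(triethylsilyloxy)dodeca-2,6,10-trienoate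
Product: 21 methyl (2Z,4R,6Z,10Z)-4-{[(2R,3S)-2,3-dimethyloxirane-2-carbonyl]oxy}-6-[(tert-butyldimethylsilyloxy)methyl]-10-methyl-12-oxo-2-[(4,4,5,5-tetramethyl-1,3,2-dioxaborolan-2-yl)methyl]dodeca-2,6,10-trienoate
Conditions: (COCl)2, DMSO, CH2Cl2, −78 °C; then Et3N, −78 → −20 °C
Reagents that add atoms: none
Why: Swern conditions oxidise a primary TES ether directly to the aldehyde (oxidative desilylation) while the TBS ether, the deactivated allylboronate and the esters are inert.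

**Step 13**
Reactants: 21 methyl (2Z,4R,6Z,10Z)-4-{[(2R,3S)-2,3-dimethyloxirane-2-carbonyl]oxy}-6-[(tert-butyldimethylsilyloxy)methyl]-10-methyl-12-oxo-2-[(4,4,5,5-tetramethyl-1,3,2-dioxaborolan-2-yl)methyl]dodeca-2,6,10-trienoate
Product: 23 (6R,7R,8R)-14-(tert-butyldimethylsilyloxy)-8-{[(2R,3S)-2,3-dimethyloxirane-2-carbonyl]oxy}germacra-1(10),4,11(13)-trien-12,6-olide (C4=C5 cis in the ring; C1=C10 trans in the ring), via borate ester 22 (not isolated)
Conditions: (S)-TRIP (20 mol%), PhMe, 2 mM (slow addition), 50 °C; then PPTS (cat.), rt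
Reagents that add atoms: none
Why: Proposed new method: a chiral phosphoric acid-catalysed intramolecular allylboration of an enal by a 2-alkoxycarbonyl allylboronate that closes the ten-membered carbocycle at C6–C7, where the acid hydrogen-bonds the boronate oxygen and the formyl C–H in a closed chair (Zimmerman–Traxler) transition state, the CH2B-trans position of C8 places C5 and C8 anti so that attack of the borate oxygen on the methyl ester gives the 6,7-trans α-methylene lactone, the (S)-phosphate selects the aldehyde face for 6R,7R next to the fixed 8R centre, and the weak acid avoids ene cyclisation of the neral-like enal and oxirane opening; the closest known reactions are the chiral phosphoric acid-catalysed intermolecular allylboration of aldehydes with allyl pinacolboronates and the acid-promoted allylboration–lactonisation of 2-alkoxycarbonyl allylboronates.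

**Step 14**
Reactants: 23 (6R,7R,8R)-14-(tert-butyldimethylsilyloxy)-8-{[(2R,3S)-2,3-dimethyloxirane-2-carbonyl]oxy}germacra-1(10),4,11(13)-trien-12,6-olide
Product: 24 (6R,7R,8R)-8-{[(2R,3S)-2,3-dimethyloxirane-2-carbonyl]oxy}-14-hydroxygermacra-1(10),4,11(13)-trien-12,6-olide
Conditions: HF·pyridine, pyridine, THF, 0 °C
Reagents that add atoms: none
Why: Buffered fluoride desilylation frees the primary allylic alcohol without touching the lactone, the ester or the oxirane.

**Step 15**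
Reactants: 24 (6R,7R,8R)-8-{[(2R,3S)-2,3-dimethyloxirane-2-carbonyl]oxy}-14-hydroxygermacra-1(10),4,11(13)-trien-12,6-olide
Product: 25 (1R,6R,7R,8R,10S)-1,10-epoxy-8-{[(2R,3S)-2,3-dimethyloxirane-2-carbonyl]oxy}-14-hydroxygermacra-4,11(13)-dien-12,6-olide
Conditions: VO(acac)2 (5 mol%), t-BuOOH, CH2Cl2, 0 °C
Reagents that add atoms: tert-butyl hydroperoxide, CC(C)(C)OO
Why: Hydroxyl-directed epoxidation delivers oxygen only to the C1=C10 alkene, and this trans ring alkene can be reached only from its outer face, which is expected (not proven for this ring) to give the (1R,10S)-oxirane as in peracid epoxidations of germacranolides.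

**Step 16**
Reactants: 25 (1R,6R,7R,8R,10S)-1,10-epoxy-8-{[(2R,3S)-2,3-dimethyloxirane-2-carbonyl]oxy}-14-hydroxygermacra-4,11(13)-dien-12,6-olide
Product: 26 target, (1R,6R,7R,8R,10S)-14-acetoxy-1,10-epoxy-8-{[(2R,3S)-2,3-dimethyloxirane-2-carbonyl]oxy}germacra-4,11(13)-dien-12,6-olide
Conditions: Ac2O, pyridine, DMAP (cat.), CH2Cl2, 0 °C
Reagents that add atoms: acetic anhydride, CC(=O)OC(C)=O
Why: Standard acetylation of the primary epoxy alcohol gives the target.

**Compound list**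
1 | (E)-2-methylbut-2-enal (tiglic aldehyde) | C/C=C(\C)C=O | starting material
2 | (2R,3S)-2,3-dimethyloxirane-2-carbaldehyde | O=C[C@]1(C)O[C@H]1C | intermediate
3 | (2R,3S)-2,3-dimethyloxirane-2-carboxylic acid | OC(=O)[C@]1(C)O[C@H]1C | intermediate
4 | nerol, (2Z)-3,7-dimethylocta-2,6-dien-1-ol | CC(C)=CCC/C(C)=C\CO | starting material
5 | triethyl{[(2Z)-3,7-dimethylocta-2,6-dien-1-yl]oxy}silane | CC(C)=CCC/C(C)=C\CO[Si](CC)(CC)CC | intermediate
6 | (4Z)-4-methyl-6-(triethylsilyloxy)hex-4-enal | O=CCC/C(C)=C\CO[Si](CC)(CC)CC | intermediate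
7 | 2-bromoprop-2-en-1-ol | OCC(Br)=C | starting material
8 | (2-bromoprop-2-en-1-yloxy)(tert-butyl)dimethylsilane | C=C(Br)CO[Si](C)(C)C(C)(C)C | intermediate
9 | [3-(tert-butyldimethylsilyloxy)prop-1-en-2-yl]lithium (not isolated) | [Li]C(=C)CO[Si](C)(C)C(C)(C)C | intermediate
10 | rac-(6Z)-2-[(tert-butyldimethylsilyloxy)methyl]-6-methyl-8-(triethylsilyloxy)octa-1,6-dien-3-ol | C=C(CO[Si](C)(C)C(C)(C)C)C(O)CC/C(C)=C\CO[Si](CC)(CC)CC | intermediate
11 | vinyl ether of 10, rac-(6Z)-2-[(tert-butyldimethylsilyloxy)methyl]-3-(ethenyloxy)-6-methyl-8-(triethylsilyloxy)octa-1,6-diene (not isolated) | C=COC(CC/C(C)=C\CO[Si](CC)(CC)CC)C(=C)CO[Si](C)(C)C(C)(C)C | intermediate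
12 | (4Z,8Z)-4-[(tert-butyldimethylsilyloxy)methyl]-8-methyl-10-(triethylsilyloxy)deca-4,8-dienal | O=CCC/C(CO[Si](C)(C)C(C)(C)C)=C/CC/C(C)=C\CO[Si](CC)(CC)CC | intermediate
13 | methyl 2-[bis(2,2,2-trifluoroethoxy)phosphoryl]acetate | COC(=O)CP(=O)(OCC(F)(F)F)OCC(F)(F)F | starting material
14 | methyl 2-bromo-2-[bis(2,2,2-trifluoroethoxy)phosphoryl]acetate (racemic) | COC(=O)C(Br)P(=O)(OCC(F)(F)F)OCC(F)(F)F | intermediate
15 | (2S,4Z,8Z)-2-chloro-4-[(tert-butyldimethylsilyloxy)methyl]-8-methyl-10-(triethylsilyloxy)deca-4,8-dienal (not isolated) | O=C[C@@H](Cl)C/C(CO[Si](C)(C)C(C)(C)C)=C/CC/C(C)=C\CO[Si](CC)(CC)CC | intermediate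
16 | methyl (2E,4S,6Z,10Z)-2-bromo-4-chloro-6-[(tert-butyldimethylsilyloxy)methyl]-10-methyl-12-(triethylsilyloxy)dodeca-2,6,10-trienoate | COC(=O)/C(Br)=C\[C@@H](Cl)C/C(CO[Si](C)(C)C(C)(C)C)=C/CC/C(C)=C\CO[Si](CC)(CC)CC | intermediate
17 | methyl (2E,4R,6Z,10Z)-2-bromo-4-{[(2R,3S)-2,3-dimethyloxirane-2-carbonyl]oxy}-6-[(tert-butyldimethylsilyloxy)methyl]-10-methyl-12-(triethylsilyloxy)dodeca-2,6,10-trienoate | COC(=O)/C(Br)=C\[C@H](OC(=O)[C@]1(C)O[C@H]1C)C/C(CO[Si](C)(C)C(C)(C)C)=C/CC/C(C)=C\CO[Si](CC)(CC)CC | intermediate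
18 | 2-(iodomethyl)-4,4,5,5-tetramethyl-1,3,2-dioxaborolane | ICB1OC(C)(C)C(C)(C)O1 | starting material
19 | iodo[(4,4,5,5-tetramethyl-1,3,2-dioxaborolan-2-yl)methyl]zinc (not isolated) | I[Zn]CB1OC(C)(C)C(C)(C)O1 | intermediate
20 | methyl (2Z,4R,6Z,10Z)-4-{[(2R,3S)-2,3-dimethyloxirane-2-carbonyl]oxy}-6-[(tert-butyldimethylsilyloxy)methyl]-10-methyl-2-[(4,4,5,5-tetramethyl-1,3,2-dioxaborolan-2-yl)methyl]-12-(triethylsilyloxy)dodeca-2,6,10-trienoate | COC(=O)/C(CB1OC(C)(C)C(C)(C)O1)=C\[C@H](OC(=O)[C@]2(C)O[C@H]2C)C/C(CO[Si](C)(C)C(C)(C)C)=C/CC/C(C)=C\CO[Si](CC)(CC)CC | intermediate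
21 | methyl (2Z,4R,6Z,10Z)-4-{[(2R,3S)-2,3-dimethyloxirane-2-carbonyl]oxy}-6-[(tert-butyldimethylsilyloxy)methyl]-10-methyl-12-oxo-2-[(4,4,5,5-tetramethyl-1,3,2-dioxaborolan-2-yl)methyl]dodeca-2,6,10-trienoate | COC(=O)/C(CB1OC(C)(C)C(C)(C)O1)=C\[C@H](OC(=O)[C@]2(C)O[C@H]2C)C/C(CO[Si](C)(C)C(C)(C)C)=C/CC/C(C)=C\C=O | intermediate
22 | ring-closed C6–O–Bpin borate of the open hydroxy ester: methyl 2-(ten-membered ring)acrylate with ring configuration as in 23 (not isolated) | COC(=O)C(=C)[C@H]1[C@H](OB2OC(C)(C)C(C)(C)O2)/C=C(/C)CC/C=C(\CO[Si](C)(C)C(C)(C)C)C[C@H]1OC(=O)[C@]3(C)O[C@H]3C | intermediate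
23 | (6R,7R,8R)-14-(tert-butyldimethylsilyloxy)-8-{[(2R,3S)-2,3-dimethyloxirane-2-carbonyl]oxy}germacra-1(10),4,11(13)-trien-12,6-olide | C=C1C(=O)O[C@@H]2/C=C(/C)CC/C=C(\CO[Si](C)(C)C(C)(C)C)C[C@@H](OC(=O)[C@]3(C)O[C@H]3C)[C@@H]12 | intermediate
24 | (6R,7R,8R)-8-{[(2R,3S)-2,3-dimethyloxirane-2-carbonyl]oxy}-14-hydroxygermacra-1(10),4,11(13)-trien-12,6-olide | C=C1C(=O)O[C@@H]2/C=C(/C)CC/C=C(\CO)C[C@@H](OC(=O)[C@]3(C)O[C@H]3C)[C@@H]12 | intermediate
25 | (1R,6R,7R,8R,10S)-1,10-epoxy-8-{[(2R,3S)-2,3-dimethyloxirane-2-carbonyl]oxy}-14-hydroxygermacra-4,11(13)-dien-12,6-olide | C=C1C(=O)O[C@@H]2/C=C(/C)CC[C@H]3O[C@]3(CO)C[C@@H](OC(=O)[C@]3(C)O[C@H]3C)[C@@H]12 | intermediate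
26 | (1R,6R,7R,8R,10S)-14-acetoxy-1,10-epoxy-8-{[(2R,3S)-2,3-dimethyloxirane-2-carbonyl]oxy}germacra-4,11(13)-dien-12,6-olide | C=C1C(=O)O[C@@H]2/C=C(/C)CC[C@H]3O[C@]3(COC(C)=O)C[C@@H](OC(=O)[C@]3(C)O[C@H]3C)[C@@H]12 | target

**Step count**
Total: 16 steps. Longest linear sequence: 12 steps from nerol (steps 3, 4, 6, 7, 9, 10, 11, 12, 13, 14, 15, 16).

**Three steps most likely to fail**

Step 13 (the proposed new ring closure). The weak acid may not activate the deactivated allylboronate, oligomers may form, or the C8 centre may override the catalyst. The fallback is known chemistry: the chromium-mediated Nozaki–Hiyama-type allylation of an aldehyde by a 2-(bromomethyl)acrylate, the ring closure established for germacranolide lactones. It sets out from 17 and comes back at 23. Stille coupling of 17 with Bu3SnCH2OH (Pd(PPh3)4, dioxane, 80 °C) gives methyl (2Z,4R,6Z,10Z)-4-{[(2R,3S)-2,3-dimethyloxirane-2-carbonyl]oxy}-2-(hydroxymethyl)-6-[(tert-butyldimethylsilyloxy)methyl]-10-methyl-12-(triethylsilyloxy)dodeca-2,6,10-trienoate F1. CBr4, PPh3 and 2,6-lutidine convert it into the allylic bromide methyl (2E,4R,6Z,10Z)-2-(bromomethyl)-4-{[(2R,3S)-2,3-dimethyloxirane-2-carbonyl]oxy}-6-[(tert-butyldimethylsilyloxy)methyl]-10-methyl-12-(triethylsilyloxy)dodeca-2,6,10-trienoate F2. Swern oxidation as in step 12 (i-Pr2NEt as base) gives the bromo enal methyl (2E,4R,6Z,10Z)-2-(bromomethyl)-4-{[(2R,3S)-2,3-dimethyloxirane-2-carbonyl]oxy}-6-[(tert-butyldimethylsilyloxy)methyl]-10-methyl-12-oxododeca-2,6,10-trienoate F3. Slow addition of F3 to CrCl2 (10 equiv) in THF/DMF at 2 mM, then PPTS, closes the ring and the lactone to 23. The organochromium intermediate equilibrates, so the bromide geometry does not matter, and its chair transition state again favours the 6,7-trans lactone; the face relative to C8 is then substrate-controlled.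

Step 10 (with the chloride made in step 9). Elimination to a dienoate or erosion of the C8 configuration by chloride exchange can compete with the SN2 reaction. The fallback makes the C8–O bond by α-oxygenation with retention instead of displacement; it sets out from 12 and comes back at 17. L-Proline (20 mol%) and nitrosobenzene in DMSO give the (2R)-2-(anilinooxy) aldehyde F4. NaBH4 in MeOH in the same pot gives the (2R)-2-(anilinooxy) alcohol F5, and Zn/AcOH cleaves the N–O bond to (2R,4Z,8Z)-4-[(tert-butyldimethylsilyloxy)methyl]-8-methyl-10-(triethylsilyloxy)deca-4,8-diene-1,2-diol F6. Allyl chloroformate and pyridine at −40 °C protect the primary hydroxyl as the allyl carbonate F7. Acid 3 with DCC/DMAP acylates the secondary hydroxyl to the ester F8. Pd(PPh3)4 and morpholine remove the allyl carbonate to give the primary alcohol F9, and Dess–Martin periodinane gives the (2R)-2-acyloxy aldehyde F10. Olefination of F10 with 14 (KOt-Bu, 18-crown-6, THF, −78 °C) returns 17.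

Step 15 (site and face of the epoxidation). The ring conformer that reacts may expose the other face of C1=C10, or C4=C5 may compete. The fallback replaces hydroxyl direction by catalyst control and changes the order; it sets out from 24 and comes back at 26. Acetylation of 24 (Ac2O, pyridine, DMAP) gives (6R,7R,8R)-14-acetoxy-8-{[(2R,3S)-2,3-dimethyloxirane-2-carbonyl]oxy}germacra-1(10),4,11(13)-trien-12,6-olide F11. Shi epoxidation of F11 (fructose-derived ketone catalyst or its enantiomer, KHSO5, K2CO3 buffer, MeCN/dimethoxymethane/H2O, 0 °C) then gives 26, the chiral dioxirane selecting the reacting conformer of the strained trans alkene.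

**Further compounds**
F1 | step 13 | methyl (2Z,4R,6Z,10Z)-4-{[(2R,3S)-2,3-dimethyloxirane-2-carbonyl]oxy}-2-(hydroxymethyl)-6-[(tert-butyldimethylsilyloxy)methyl]-10-methyl-12-(triethylsilyloxy)dodeca-2,6,10-trienoate | COC(=O)/C(CO)=C\[C@H](OC(=O)[C@]1(C)O[C@H]1C)C/C(CO[Si](C)(C)C(C)(C)C)=C/CC/C(C)=C\CO[Si](CC)(CC)CC
F2 | step 13 | methyl (2E,4R,6Z,10Z)-2-(bromomethyl)-4-{[(2R,3S)-2,3-dimethyloxirane-2-carbonyl]oxy}-6-[(tert-butyldimethylsilyloxy)methyl]-10-methyl-12-(triethylsilyloxy)dodeca-2,6,10-trienoate | COC(=O)/C(CBr)=C\[C@H](OC(=O)[C@]1(C)O[C@H]1C)C/C(CO[Si](C)(C)C(C)(C)C)=C/CC/C(C)=C\CO[Si](CC)(CC)CC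
F3 | step 13 | methyl (2E,4R,6Z,10Z)-2-(bromomethyl)-4-{[(2R,3S)-2,3-dimethyloxirane-2-carbonyl]oxy}-6-[(tert-butyldimethylsilyloxy)methyl]-10-methyl-12-oxododeca-2,6,10-trienoate | COC(=O)/C(CBr)=C\[C@H](OC(=O)[C@]1(C)O[C@H]1C)C/C(CO[Si](C)(C)C(C)(C)C)=C/CC/C(C)=C\C=O
F4 | step 10 | (2R,4Z,8Z)-2-(anilinooxy)-4-[(tert-butyldimethylsilyloxy)methyl]-8-methyl-10-(triethylsilyloxy)deca-4,8-dienal | O=C[C@H](ONc1ccccc1)C/C(CO[Si](C)(C)C(C)(C)C)=C/CC/C(C)=C\CO[Si](CC)(CC)CC
F5 | step 10 | (2R,4Z,8Z)-2-(anilinooxy)-4-[(tert-butyldimethylsilyloxy)methyl]-8-methyl-10-(triethylsilyloxy)deca-4,8-dien-1-ol | OC[C@H](ONc1ccccc1)C/C(CO[Si](C)(C)C(C)(C)C)=C/CC/C(C)=C\CO[Si](CC)(CC)CC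
F6 | step 10 | (2R,4Z,8Z)-4-[(tert-butyldimethylsilyloxy)methyl]-8-methyl-10-(triethylsilyloxy)deca-4,8-diene-1,2-diol | OC[C@H](O)C/C(CO[Si](C)(C)C(C)(C)C)=C/CC/C(C)=C\CO[Si](CC)(CC)CC
F7 | step 10 | allyl (2R,4Z,8Z)-2-hydroxy-4-[(tert-butyldimethylsilyloxy)methyl]-8-methyl-10-(triethylsilyloxy)deca-4,8-dien-1-yl carbonate | C=CCOC(=O)OC[C@H](O)C/C(CO[Si](C)(C)C(C)(C)C)=C/CC/C(C)=C\CO[Si](CC)(CC)CC
F8 | step 10 | (2R,4Z,8Z)-1-(allyloxycarbonyloxy)-4-[(tert-butyldimethylsilyloxy)methyl]-8-methyl-10-(triethylsilyloxy)deca-4,8-dien-2-yl (2R,3S)-2,3-dimethyloxirane-2-carboxylate | C=CCOC(=O)OC[C@H](OC(=O)[C@]1(C)O[C@H]1C)C/C(CO[Si](C)(C)C(C)(C)C)=C/CC/C(C)=C\CO[Si](CC)(CC)CC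
F9 | step 10 | (2R,4Z,8Z)-1-hydroxy-4-[(tert-butyldimethylsilyloxy)methyl]-8-methyl-10-(triethylsilyloxy)deca-4,8-dien-2-yl (2R,3S)-2,3-dimethyloxirane-2-carboxylate | OC[C@H](OC(=O)[C@]1(C)O[C@H]1C)C/C(CO[Si](C)(C)C(C)(C)C)=C/CC/C(C)=C\CO[Si](CC)(CC)CC
F10 | step 10 | (2R,4Z,8Z)-4-[(tert-butyldimethylsilyloxy)methyl]-8-methyl-1-oxo-10-(triethylsilyloxy)deca-4,8-dien-2-yl (2R,3S)-2,3-dimethyloxirane-2-carboxylate | O=C[C@H](OC(=O)[C@]1(C)O[C@H]1C)C/C(CO[Si](C)(C)C(C)(C)C)=C/CC/C(C)=C\CO[Si](CC)(CC)CC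
F11 | step 15 | (6R,7R,8R)-14-acetoxy-8-{[(2R,3S)-2,3-dimethyloxirane-2-carbonyl]oxy}germacra-1(10),4,11(13)-trien-12,6-olide | C=C1C(=O)O[C@@H]2/C=C(/C)CC/C=C(\COC(C)=O)C[C@@H](OC(=O)[C@]3(C)O[C@H]3C)[C@@H]12
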